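Percent of the substrate charged per second is the unit to read the dusk run in, and you want the Monday, Sunday and Tuesday flasks below from that one run.

| setting | dusk | Sunday's | Monday's | Tuesday's |
|---|---|---|---|---|
| substrate | 20 mM | 20 mM | 20 mM | 20 mM |
| coupling partner | 30 mM | 60.0 mM | 60.0 mM | 60.0 mM |
| free catalyst | 100 µM | 100 µM | 100 µM | 100 µM |
| added ligand | 0.12 mM | 0.12 mM | 0.12 mM | 0.12 mM |
| temperature | 25 °C | 45 °C | 25 °C | 65 °C |
| remark | run made earlier |  |  |  |
| time |  | 6.0 min | 6.0 min | 6.0 min |

dusk run (percent of the substrate charged)

| time / s | over-reaction product / % | target / % | catalyst intermediate C / % | substrate / % |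
|---|---|---|---|---|
| 20.0 | 0 | 3.7 | 0 | 96.0 |
| 40.0 | 0.2 | 7.4 | 0.4 | 92.8 |
| 50.0 | 0.1 | 9.3 | 0.2 | 91.0 |
| 80.0 | 0 | 14.3 | 0 | 84.6 |

(scatter of a reading: 0.3 percentage points)

- the numbers in the tables scatter by 0.3 percentage points (one standard deviation)
- on the list of suspects stand: catalyst intermediate C -> free catalyst + target; target -> over-reaction product; free catalyst + added ligand <-> idle complex; substrate + catalyst intermediate B -> catalyst intermediate C; coupling partner + free catalyst -> catalyst intermediate A; catalyst intermediate A -> catalyst intermediate B
- the earlier runs do not show what temperature does; that part of a forecast is a guess

- which of these there is most of at the end, counted by the substrate in it, Sunday's (catalyst intermediate C / over-reaction product / substrate / target)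
- which of these there is most of at the end, counted by the substrate in it, Monday's (catalyst intermediate C / over-reaction product / substrate / target)
- which of these there is most of at the end, counted by the substrate in it, Tuesday's (catalyst intermediate C / over-reaction product / substrate / target)
- amount of the one of these that there is most of at the end, in percent of the substrate charged, Sunday's
- amount of the one of these that there is most of at the end, in percent of the substrate charged, Monday's
- amount of the one of these that there is most of at the end, in percent of the substrate charged, Tuesday's

**Straight line.** In the dusk run, target reads 7.4% at 40.0 s and 14.3% at 80.0 s, so twice the time gives about twice the amount, although substrate has fallen to 84.6%. A straight line from the 40.0 s reading would put 14.8% at 80.0 s, and the reading falls 0.5 percentage points short of that. A rate that falls with [substrate] could give this bend, and with a scatter of 0.3 points per reading you cannot tell it from a straight line, so the order in substrate stays open. You take the straight line only as a working rate, about 0.358 s⁻¹ per catalyst.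

**Clearing time.** Dividing the last time by the last target reading gives 9.32 min, and this is the clearing time, the time the dusk rate needs to turn the whole substrate charge. Monday's, at the same temperature, runs 6.0 min, so your own reckoning turns 64.4% of the substrate if the rate holds. In powers of ten, the asked time stands 0.191 of a decade short of clearing.

**Weak link.** Monday's carries twice the dusk partner, and a rate proportional to [coupling partner] would gain 0.301 of a decade, which carries past clearing, to 129% of the charge on paper. The dusk run might test this, since it used 9.53% of its partner by the last reading. A proportional rate would make the second stretch gain about 0.35 points less than the first, but each reading scatters by 0.3 points, so the bend cannot be read. The link stays a bracket, and you commit to the measured rate: about 64.4% target on Monday's. For Sunday's and Tuesday's, the dusk run holds no temperature term, so anything said of them is a guess.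

**The forecast.** It names target for Sunday's at 89% (72% to 98%), target for Monday's at 82% (63% to 97%), and target for Tuesday's at 66% (40% to 93%). For Monday's its ground is that “Doubling the partner therefore gives between 1× and 2× the rate.” For Sunday's and Tuesday's it assumes a rough Arrhenius rise of about 6× at 45 °C and about 30× at 65 °C, with the coupling finished within a minute or two and the target then slowly over-reacting. Its Monday value stands higher than your reckoning, because it takes a point inside the bracket.

**The flasks.** Sunday's ends with target on top at 56.0%, Monday's with target at 64.5%, and Tuesday's with over-reaction product at 98.9%.

    catalyst intermediate C → free catalyst + target (k = 3.80 s⁻¹, Ea = 72.0 kJ mol⁻¹)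
    target → over-reaction product (k = 2.20 × 10⁻⁴ s⁻¹, Ea = 86.0 kJ mol⁻¹)
    free catalyst + added ligand ⇌ idle complex, settled at all times (K = 7600 M⁻¹, ΔH = 6.00 kJ mol⁻¹)
    substrate + catalyst intermediate B → catalyst intermediate C (k = 190 M⁻¹ s⁻¹, Ea = 43.0 kJ mol⁻¹)
    coupling partner + free catalyst → catalyst intermediate A (k = 190 M⁻¹ s⁻¹, Ea = 42.0 kJ mol⁻¹)
    catalyst intermediate A → catalyst intermediate B (k = 0.560 s⁻¹, Ea = 68.0 kJ mol⁻¹)
    (constants at 25 °C)

**Monday's rates.** In Monday's flask at 6.00 min, free catalyst has a half-life of 0.079 s against the partner, far shorter than the 1.2 s of catalyst intermediate A turning into catalyst intermediate B; A, the resting state there, holds 58.3% of the catalyst, and the substrate used, 67.2%, stands beside the 64.4% from the clearing time. Stretched to the neighbour flask with 34 mM of substrate, the clearing time gives 37.9% turned, and that flask ends with 41.6% target and 1.69% over-reaction product.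

All runs come from a simulation for an exercise, noise included.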